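**Strategy.** Ring atoms: C1 (CMe2), C2 (CHBr), C3 (alkylidene carbon), C4 (CHCl), C5 (CH2), C6 (CHCl); side chain C7, C8. The arc C5–C6–C1–C2, with the C6 stereocentre next to quaternary C1, is drawn from a strained (3R)-3-alkoxy-2,2-dimethylcyclobutanone. Zerovalent nickel cleaves its acyl–CH2 bond and inserts a silylated 3-alkynoate, forming C5–C4 and C3–C2 at once and expanding the four-membered ring to the cyclohexenone with C6 retained. The acetate arm then lactonises onto C2–OH; the butenolide locks the C3=C7 geometry, and three C–O bonds (C4, C6, C2) plus C8–O are finally exchanged for halide, the ring centres with inversion.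

Key step: step 4

Remark on the chemistry: the two C3 epimers formed in step 2 are diastereomers (the ether carbon is stereodefined) and are taken to be separable by chromatography; the (3R,1′S)-isomer is carried on.

**Step 1**
Reactants: 1 (1S)-1-(4-methoxyphenyl)ethan-1-ol; 2 butyl vinyl ether
Product: 3 1-[(1S)-1-(ethenyloxy)ethyl]-4-methoxybenzene
Conditions: Pd(OAc)2 (2 mol %), 4,7-diphenyl-1,10-phenanthroline (2 mol %), Et3N (5 mol %), neat 2, 75 °C
Reagents that add atoms: none
Why: Transfer vinylation (transetherification) catalysed by divalent palladium exchanges the alkoxy group on the vinyl ether without breaking the carbinol C–O bond, so the (S)-centre is retained.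

**Step 2**
Reactants: 3 1-[(1S)-1-(ethenyloxy)ethyl]-4-methoxybenzene; 4 isobutyryl chloride
Product: 6 (3R)-3-[(1S)-1-(4-methoxyphenyl)ethoxy]-2,2-dimethylcyclobutan-1-one, via dimethylketene 5 (not isolated)
Conditions: Et3N, MeCN, reflux (4 added slowly); chromatographic separation of the C3 epimers
Reagents that add atoms: none
Why: Dehydrochlorination of 4 gives dimethylketene 5, which adds to the electron-rich vinyl ether in a thermal ketene–enol ether [2+2] cycloaddition (acyl carbon to the CH2 terminus, CMe2 to the O-bearing carbon); the new C3 centre (later C6) forms under only weak control by the (S)-ether carbon, and the (3R)-epimer is isolated as a single diastereomer.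

**Step 3**
Reactants: 7 ethynyltrimethylsilane; 8 ethyl diazoacetate
Product: 9 ethyl 4-(trimethylsilyl)but-3-ynoate
Conditions: CuI (5 mol %), MeCN, rt
Reagents that add atoms: none
Why: Coupling of a terminal alkyne with a diazoacetate under catalysis by monovalent copper (copper acetylide/carbene coupling) should give the 3-alkynoate directly, with loss of N2 and no stereocentre formed.

**Step 4**
Reactants: 6 (3R)-3-[(1S)-1-(4-methoxyphenyl)ethoxy]-2,2-dimethylcyclobutan-1-one; 9 ethyl 4-(trimethylsilyl)but-3-ynoate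
Product: 10 ethyl 2-[(4R)-4-[(1S)-1-(4-methoxyphenyl)ethoxy]-5,5-dimethyl-6-oxo-2-(trimethylsilyl)cyclohex-1-en-1-yl]acetate
Conditions: Ni(cod)2 (10 mol %), PCy3 (20 mol %), toluene, 90 °C, slow addition of 9
Reagents that add atoms: none
Why: Zerovalent nickel couples the strained C=O of 6 and the alkyne of 9 oxidatively to an oxanickelacyclopentene (C3–C2 bond), β-carbon elimination then breaks the acyl–CH2 bond of the four-membered ring, and C(sp2)–C(sp3) reductive elimination forms C5–C4, so both bonds arise in one catalytic cycle. The closest known reaction type is the nickel-catalysed intermolecular alkyne insertion into cyclobutanones (formal [4+2] annulation), with the bond selectivity known for 2-substituted four-membered ketones such as azetidin-3-ones. The cyclohexenone ring closes by two-carbon ring expansion, the last bond coming from reductive elimination out of a seven-membered nickelacycle. No stereocentre is created; C6 is not on the cleaved bond and keeps its (R)-configuration, from which the C2 and C4 centres are later relayed. Two selectivities are needed: cleavage of the CH2–acyl rather than the CMe2–acyl bond, secured by the preference of nickel for the unhindered primary alkyl, and alkyne regiochemistry with the silyl-bearing carbon on nickel (then C4) and the CH2CO2Et-bearing carbon on the carbonyl carbon, secured by the usual α-silyl preference in oxidative cyclisation. The bulky benzylic ether at C6 is meant to slow β-alkoxide elimination from the alkylnickel intermediate.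

**Step 5**
Reactants: 10 ethyl 2-[(4R)-4-[(1S)-1-(4-methoxyphenyl)ethoxy]-5,5-dimethyl-6-oxo-2-(trimethylsilyl)cyclohex-1-en-1-yl]acetate
Product: 12 (6R,7aR)-6-[(1S)-1-(4-methoxyphenyl)ethoxy]-7,7-dimethyl-4-(trimethylsilyl)-5,6,7,7a-tetrahydro-1-benzofuran-2(3H)-one, via hydroxy ester 11 (not isolated)
Conditions: NaBH4, CeCl3·7H2O, MeOH, −40 °C; AcOH quench; then PPTS (cat.), CH2Cl2, rt
Reagents that add atoms: none
Why: Luche 1,2-reduction: hydride should add to C2 along the axial trajectory on the face away from the pseudoaxial C1 methyl, so the new C2–O bond is equatorial and cis to the equatorial C6–O bond (6R in 11), and the γ-hydroxy ester then closes to the five-membered lactone that will fix the C3=C7 geometry.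

**Step 6**
Reactants: 12 (6R,7aR)-6-[(1S)-1-(4-methoxyphenyl)ethoxy]-7,7-dimethyl-4-(trimethylsilyl)-5,6,7,7a-tetrahydro-1-benzofuran-2(3H)-one
Product: 13 (6R,7aS)-6-hydroxy-7,7-dimethyl-5,6,7,7a-tetrahydro-1-benzofuran-2(3H)-one
Conditions: CF3CO2H, anisole, CH2Cl2, 0 °C → rt; aq. NaHCO3
Reagents that add atoms: none
Why: Protodesilylation by ipso-protonation at C4 (β-silyl-stabilised tertiary cation at C3, then loss of silicon) leaves the C3=C4 alkene in place, and the same acid cleaves the p-methoxy-α-methylbenzyl ether through its benzylic cation (captured by anisole) to free C6–OH; no stereocentre is touched.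

**Step 7**
Reactants: 13 (6R,7aS)-6-hydroxy-7,7-dimethyl-5,6,7,7a-tetrahydro-1-benzofuran-2(3H)-one
Product: 15 (4R,6R,7aR)-4,6-dihydroxy-7,7-dimethyl-5,6,7,7a-tetrahydro-1-benzofuran-2(4H)-one, via epoxy lactone 14 (not isolated)
Conditions: mCPBA, NaHCO3, CH2Cl2, 0 °C; then Et3N, rt
Reagents that add atoms: mCPBA, O=C(OO)c1cccc(Cl)c1
Why: Prilezhaev epoxidation should occur on the face opposite to the pseudoaxial C1 methyl and to the C2 and C6 oxygens, and amine-triggered E1cB opening of the β,γ-epoxy lactone (deprotonation at C7) moves the alkene into conjugation inside the lactone ring, so C8 is held cis to C2 and C4–OH ends axial and trans to both other oxygens (4R).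

**Step 8**
Reactants: 15 (4R,6R,7aR)-4,6-dihydroxy-7,7-dimethyl-5,6,7,7a-tetrahydro-1-benzofuran-2(4H)-one
Product: 16 (4S,6S,7aR)-4,6-dichloro-7,7-dimethyl-5,6,7,7a-tetrahydro-1-benzofuran-2(4H)-one
Conditions: PPh3, CCl4, MeCN, rt → 70 °C
Reagents that add atoms: carbon tetrachloride, ClC(Cl)(Cl)Cl
Why: Appel reaction: both alkoxyphosphonium ions should be displaced by chloride in SN2 fashion with inversion, the allylic axial C4 centre at room temperature and the neopentyl equatorial C6 centre on heating, giving the (4S,6S)-dichloride with C4–Cl trans to C6–Cl.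

**Step 9**
Reactants: 16 (4S,6S,7aR)-4,6-dichloro-7,7-dimethyl-5,6,7,7a-tetrahydro-1-benzofuran-2(4H)-one
Product: 18 (1R,2E,3S,5S)-3,5-dichloro-2-(2-hydroxyethylidene)-6,6-dimethylcyclohexan-1-ol, via lactol 17 (not isolated)
Conditions: i-Bu2AlH (4 equiv), CH2Cl2, −78 → 0 °C; aq. potassium sodium tartrate
Reagents that add atoms: none
Why: Diisobutylaluminium hydride reduces the butenolide by 1,2-addition through lactol 17 to the ene-1,4-diol without touching the C–Cl bonds or any stereocentre, and the alkene geometry (C8 cis to C2) is inherited from the five-membered ring.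

**Step 10**
Reactants: 18 (1R,2E,3S,5S)-3,5-dichloro-2-(2-hydroxyethylidene)-6,6-dimethylcyclohexan-1-ol
Product: 19 (2S,3Z,4S,6S)-2-bromo-3-(2-bromoethylidene)-4,6-dichloro-1,1-dimethylcyclohexane (CNP0137413.1)
Conditions: CBr4, PPh3, CH2Cl2, −20 → 0 °C
Reagents that add atoms: carbon tetrabromide, BrC(Br)(Br)Br
Why: Appel bromination converts the primary allylic alcohol first and then displaces the C2 alkoxyphosphonium ion by bromide in an SN2 step with inversion, turning the (R)-carbinol into the (S)-bromide cis to C6–Cl; low temperature disfavours SN2′ attack at C7.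

**Compound list**
1 | (1S)-1-(4-methoxyphenyl)ethan-1-ol | C[C@H](O)c1ccc(OC)cc1 | starting material
2 | butyl vinyl ether | C=COCCCC | starting material
3 | 1-[(1S)-1-(ethenyloxy)ethyl]-4-methoxybenzene | C=CO[C@@H](C)c1ccc(OC)cc1 | intermediate
4 | isobutyryl chloride | CC(C)C(Cl)=O | starting material
5 | dimethylketene | CC(C)=C=O | intermediate
6 | (3R)-3-[(1S)-1-(4-methoxyphenyl)ethoxy]-2,2-dimethylcyclobutan-1-one | CC1(C)C(=O)C[C@H]1O[C@@H](C)c1ccc(OC)cc1 | intermediate
7 | ethynyltrimethylsilane | C#C[Si](C)(C)C | starting material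
8 | ethyl diazoacetate | CCOC(=O)C=[N+]=[N-] | starting material
9 | ethyl 4-(trimethylsilyl)but-3-ynoate | CCOC(=O)CC#C[Si](C)(C)C | intermediate
10 | ethyl 2-[(4R)-4-[(1S)-1-(4-methoxyphenyl)ethoxy]-5,5-dimethyl-6-oxo-2-(trimethylsilyl)cyclohex-1-en-1-yl]acetate | CC1(C)C(=O)C(CC(=O)OCC)=C([Si](C)(C)C)C[C@H]1O[C@@H](C)c1ccc(OC)cc1 | intermediate
11 | ethyl 2-[(4R,6R)-6-hydroxy-4-[(1S)-1-(4-methoxyphenyl)ethoxy]-5,5-dimethyl-2-(trimethylsilyl)cyclohex-1-en-1-yl]acetate (6-OH cis to the 4-ether) | CC1(C)[C@@H](O)C(CC(=O)OCC)=C([Si](C)(C)C)C[C@H]1O[C@@H](C)c1ccc(OC)cc1 | intermediate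
12 | (6R,7aR)-6-[(1S)-1-(4-methoxyphenyl)ethoxy]-7,7-dimethyl-4-(trimethylsilyl)-5,6,7,7a-tetrahydro-1-benzofuran-2(3H)-one | CC1(C)[C@H]2OC(=O)CC2=C([Si](C)(C)C)C[C@H]1O[C@@H](C)c1ccc(OC)cc1 | intermediate
13 | (6R,7aS)-6-hydroxy-7,7-dimethyl-5,6,7,7a-tetrahydro-1-benzofuran-2(3H)-one | CC1(C)[C@H]2OC(=O)CC2=CC[C@H]1O | intermediate
14 | 3a,4-epoxide of 13, oxirane oxygen on the face opposite to O1 and to the 6-hydroxyl | CC1(C)[C@H]2OC(=O)C[C@]23O[C@@H]3C[C@H]1O | intermediate
15 | (4R,6R,7aR)-4,6-dihydroxy-7,7-dimethyl-5,6,7,7a-tetrahydro-1-benzofuran-2(4H)-one | CC1(C)[C@H]2OC(=O)C=C2[C@H](O)C[C@H]1O | intermediate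
16 | (4S,6S,7aR)-4,6-dichloro-7,7-dimethyl-5,6,7,7a-tetrahydro-1-benzofuran-2(4H)-one | CC1(C)[C@H]2OC(=O)C=C2[C@@H](Cl)C[C@@H]1Cl | intermediate
17 | (4S,6S,7aR)-4,6-dichloro-7,7-dimethyl-2,4,5,6,7,7a-hexahydro-1-benzofuran-2-ol (lactol, both anomers) | CC1(C)[C@H]2OC(O)C=C2[C@@H](Cl)C[C@@H]1Cl | intermediate
18 | (1R,2E,3S,5S)-3,5-dichloro-2-(2-hydroxyethylidene)-6,6-dimethylcyclohexan-1-ol (CH2OH cis to the carbinol carbon) | CC1(C)[C@@H](O)/C(=C\CO)[C@@H](Cl)C[C@@H]1Cl | intermediate
19 | (2S,3Z,4S,6S)-2-bromo-3-(2-bromoethylidene)-4,6-dichloro-1,1-dimethylcyclohexane | CC1(C)[C@H](Br)/C(=C\CBr)[C@@H](Cl)C[C@@H]1Cl | target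

**Step count.** Total: 10 steps. Longest linear sequence: 9 steps (1, 2, 4, 5, 6, 7, 8, 9, 10); step 3 is a one-step side branch.

**Steps most likely to fail and fallbacks**

Step 4 (key step). The C–H-acidic 3-alkynoate 9 may isomerise to the allenoate and oligomerise on the basic nickel–phosphine catalyst before it can insert into the hindered, α-quaternary ketone. The fallback brings in the acetate arm at the alcohol oxidation level and adjusts it afterwards. It sets out from 6. The same nickel-catalysed insertion is run with the non-acidic alkyne tert-butyldimethyl{[4-(trimethylsilyl)but-3-yn-1-yl]oxy}silane F1 (from commercial 4-(trimethylsilyl)but-3-yn-1-ol, TBSCl, imidazole), which should give (5R)-2-{2-[(tert-butyldimethylsilyl)oxy]ethyl}-5-[(1S)-1-(4-methoxyphenyl)ethoxy]-6,6-dimethyl-3-(trimethylsilyl)cyclohex-2-en-1-one F2. Luche reduction then gives the cis-configured (1R,5R)-cyclohex-2-en-1-ol F3. Acetic-acid-buffered Bu4NF at 0 °C removes only the primary silyl ether to give (1R,5R)-2-(2-hydroxyethyl)-5-[(1S)-1-(4-methoxyphenyl)ethoxy]-6,6-dimethyl-3-(trimethylsilyl)cyclohex-2-en-1-ol F4. Oxidative lactonisation of this 1,4-diol with TEMPO/PhI(OAc)2 comes back to the route at 12.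

Step 8. Heating the neopentyl C6 alkoxyphosphonium ion may lead to E2 elimination towards C5 or to methyl migration after ionisation, and prolonged exposure to chloride may epimerise the allylic C4 chloride. The fallback separates the two substitutions and gives C6 a far better leaving group at low temperature. It sets out from 15. PPh3/hexachloroacetone at −20 °C should chlorinate only the allylic alcohol with inversion to give (4S,6R,7aR)-4-chloro-6-hydroxy-7,7-dimethyl-5,6,7,7a-tetrahydro-1-benzofuran-2(4H)-one F5. Tf2O/pyridine at −40 °C gives (4S,6R,7aR)-4-chloro-7,7-dimethyl-2-oxo-2,4,5,6,7,7a-hexahydro-1-benzofuran-6-yl trifluoromethanesulfonate F6. Displacement with Bu4NCl in CH2Cl2 at 0 °C, with inversion, comes back to the route at 16.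

Step 10. Substitution at the neopentyl, allylic C2 may proceed by allylic transposition (bromide attack at C7) or by ionisation with loss of configuration, and the cis-enediol may cyclodehydrate to the 2,5-dihydrofuran. The fallback installs the C2 bromide on the lactone, where the leaving group is the ring carboxylate and attack at C7 would break conjugation. It sets out from 16. HBr in acetic acid should open the butenolide by alkyl–oxygen cleavage at C2 with inversion to give (2Z)-2-[(2S,4S,6S)-2-bromo-4,6-dichloro-3,3-dimethylcyclohexylidene]acetic acid F7. BH3·SMe2 at 0 °C reduces the acid to (2Z)-2-[(2S,4S,6S)-2-bromo-4,6-dichloro-3,3-dimethylcyclohexylidene]ethan-1-ol F8. CBr4/PPh3 then brominates only this primary allylic alcohol and arrives at 19.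

**Further compounds**
F1 | step 4 | tert-butyldimethyl{[4-(trimethylsilyl)but-3-yn-1-yl]oxy}silane | C[Si](C)(C)C#CCCO[Si](C)(C)C(C)(C)C
F2 | step 4 | (5R)-2-{2-[(tert-butyldimethylsilyl)oxy]ethyl}-5-[(1S)-1-(4-methoxyphenyl)ethoxy]-6,6-dimethyl-3-(trimethylsilyl)cyclohex-2-en-1-one | CC1(C)C(=O)C(CCO[Si](C)(C)C(C)(C)C)=C([Si](C)(C)C)C[C@H]1O[C@@H](C)c1ccc(OC)cc1
F3 | step 4 | (1R,5R)-2-{2-[(tert-butyldimethylsilyl)oxy]ethyl}-5-[(1S)-1-(4-methoxyphenyl)ethoxy]-6,6-dimethyl-3-(trimethylsilyl)cyclohex-2-en-1-ol | CC1(C)[C@@H](O)C(CCO[Si](C)(C)C(C)(C)C)=C([Si](C)(C)C)C[C@H]1O[C@@H](C)c1ccc(OC)cc1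
F4 | step 4 | (1R,5R)-2-(2-hydroxyethyl)-5-[(1S)-1-(4-methoxyphenyl)ethoxy]-6,6-dimethyl-3-(trimethylsilyl)cyclohex-2-en-1-ol | CC1(C)[C@@H](O)C(CCO)=C([Si](C)(C)C)C[C@H]1O[C@@H](C)c1ccc(OC)cc1
F5 | step 8 | (4S,6R,7aR)-4-chloro-6-hydroxy-7,7-dimethyl-5,6,7,7a-tetrahydro-1-benzofuran-2(4H)-one | CC1(C)[C@H]2OC(=O)C=C2[C@@H](Cl)C[C@H]1O
F6 | step 8 | (4S,6R,7aR)-4-chloro-7,7-dimethyl-2-oxo-2,4,5,6,7,7a-hexahydro-1-benzofuran-6-yl trifluoromethanesulfonate | CC1(C)[C@H]2OC(=O)C=C2[C@@H](Cl)C[C@H]1OS(=O)(=O)C(F)(F)F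
F7 | step 10 | (2Z)-2-[(2S,4S,6S)-2-bromo-4,6-dichloro-3,3-dimethylcyclohexylidene]acetic acid | CC1(C)[C@H](Br)/C(=C\C(=O)O)[C@@H](Cl)C[C@@H]1Cl
F8 | step 10 | (2Z)-2-[(2S,4S,6S)-2-bromo-4,6-dichloro-3,3-dimethylcyclohexylidene]ethan-1-ol | CC1(C)[C@H](Br)/C(=C\CO)[C@@H](Cl)C[C@@H]1Cl
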